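**Plan**

- Cuts: (i) the bond from imidazole C2 to the first CH2 of the acetoxybutyl chain, made by adding C2–H across the terminal alkene of but-3-enyl acetate; (ii) the ArCH2–CH2 bond of the phenethyl linker, made as a C=C (Wittig) and then hydrogenated; (iii) the benzylic C–P bond of the Wittig salt.
- Enabling feature: in the 4,5-disubstituted imidazole ring, C2 is the only ring carbon that still carries hydrogen, and it lies between N1–H and N3. An N3-bound Rh(I) can therefore turn it into a C2-bound N-heterocyclic carbene that inserts the alkene, with no protecting or activating group.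
- Forward order: veratryl alcohol → phosphonium salt → Wittig with 4-methylimidazole-5-carbaldehyde (imidazole ring bought intact) → hydrogenation → C2–H alkylation with the acetate-bearing alkene, which should give the target directly.
- Stereochemistry: the target has no stereocentre; the only stereo element on the way, the alkene geometry of 5, is erased by hydrogenation.

Key step: step 4

Assumption: the target SMILES contains no stereocentre, stereogenic axis or stereogenic double bond, so the compound is achiral and no enantiocontrol is required.

**Route**

Step 1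
Reactants: 1 3,4-dimethoxybenzyl alcohol (veratryl alcohol)
Product: 2 (3,4-dimethoxybenzyl)triphenylphosphonium bromide
Conditions: PPh3·HBr (1.05 equiv), MeCN, reflux; precipitation with Et2O
Reagents that add atoms: triphenylphosphine hydrobromide, [Br-].c1ccc(cc1)[PH+](c1ccccc1)c1ccccc1
Why: Phosphonium salt formation from a benzylic alcohol with PPh3·HBr: acid-promoted ionisation of the electron-rich benzylic alcohol (or its conversion into the benzylic bromide) and capture by triphenylphosphine should give the salt, with water as the only co-product.

Step 2
Reactants: 2 (3,4-dimethoxybenzyl)triphenylphosphonium bromide; 3 4-methyl-1H-imidazole-5-carbaldehyde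
Product: 5 4-[(E)-2-(3,4-dimethoxyphenyl)ethenyl]-5-methyl-1H-imidazole (E/Z mixture expected), via phosphorus ylide 4 (not isolated)
Conditions: KOtBu (2.3 equiv), THF–DMF, 0 °C then 60 °C; aqueous work-up
Reagents that add atoms: none
Why: Wittig olefination, in which one equivalent of base makes the semi-stabilised benzylic ylide 4, a second is taken up by the acidic imidazole N–H, and the ylide should add to the formyl group to give the styryl imidazole (drawn as the E isomer and as the N–H tautomer that matches the target), whose geometry does not matter because step 3 saturates it.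

Step 3
Reactants: 5 4-[(E)-2-(3,4-dimethoxyphenyl)ethenyl]-5-methyl-1H-imidazole (E/Z mixture)
Product: 6 4-[2-(3,4-dimethoxyphenyl)ethyl]-5-methyl-1H-imidazole
Conditions: H2 (1 atm), 10% Pd/C, MeOH–AcOH, rt
Reagents that add atoms: none
Why: Heterogeneous catalytic hydrogenation of a conjugated disubstituted alkene should be fast while the imidazole ring, the veratryl ring and the ArCH2–CH2 bonds stay untouched; acetic acid protonates the imidazole nitrogen to limit catalyst poisoning.

Step 4
Reactants: 6 4-[2-(3,4-dimethoxyphenyl)ethyl]-5-methyl-1H-imidazole; 7 but-3-en-1-yl acetate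
Product: 8 O-acetylcypholophine, 4-{4-[2-(3,4-dimethoxyphenyl)ethyl]-5-methyl-1H-imidazol-2-yl}butyl acetate
Conditions: [RhCl(coe)2]2 (5 mol%), PCy3·HCl (15 mol%), the alkene in fivefold excess, THF, 150 °C, sealed tube
Reagents that add atoms: none
Why: The basic N3 of 6 binds Rh(I)–PCy3 and the C2–H bond is converted at the metal, by a C2–H to N–H hydrogen shift, into a C2-bound N-heterocyclic carbene complex; the terminal alkene of 7 then coordinates and inserts into the Rh–C2 bond with the metal on the internal carbon, and acid-assisted proton transfer releases the linear 2-alkylimidazole and the catalyst, so that all atoms of both partners end up in the product. The closest known reaction type is the Rh(I)/PCy3/acid-catalysed intermolecular C2-alkylation of N–H benzimidazoles and thiazoles with terminal alkenes (azole hydroheteroarylation). No ring is closed and no stereocentre is formed. Site selectivity should be complete because C4 and C5 of the imidazole ring already carry the phenethyl and methyl groups, so C2–H, flanked by N1–H and N3, is the only ring C–H and the only one that can become a carbene, while the veratryl C–H bonds have no neighbouring nitrogen. Linear (anti-Markovnikov) regiochemistry should follow from an insertion that places the bulky carbene carbon on the terminal CH2; the chemoselectivity needed is C–H addition faster than Rh–H isomerisation of 7 to the internal alkene, which the excess of the alkene and the acid co-catalyst are meant to secure, and the acetate and aryl methyl ethers are spectators.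

**Compound list**

1 | 3,4-dimethoxybenzyl alcohol (veratryl alcohol) | COc1ccc(CO)cc1OC | starting material
2 | (3,4-dimethoxybenzyl)triphenylphosphonium bromide | COc1ccc(C[P+](c2ccccc2)(c2ccccc2)c2ccccc2)cc1OC.[Br-] | intermediate
3 | 4-methyl-1H-imidazole-5-carbaldehyde | Cc1nc[nH]c1C=O | starting material
4 | (3,4-dimethoxybenzylidene)triphenylphosphorane (ylide, not isolated) | COc1ccc(C=P(c2ccccc2)(c2ccccc2)c2ccccc2)cc1OC | intermediate
5 | 4-[(E)-2-(3,4-dimethoxyphenyl)ethenyl]-5-methyl-1H-imidazole (E/Z mixture expected, E drawn) | COc1ccc(/C=C/c2nc[nH]c2C)cc1OC | intermediate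
6 | 4-[2-(3,4-dimethoxyphenyl)ethyl]-5-methyl-1H-imidazole | COc1ccc(CCc2nc[nH]c2C)cc1OC | intermediate
7 | but-3-en-1-yl acetate | C=CCCOC(C)=O | starting material
8 | O-acetylcypholophine, 4-{4-[2-(3,4-dimethoxyphenyl)ethyl]-5-methyl-1H-imidazol-2-yl}butyl acetate (achiral) | COc1ccc(CCc2nc(CCCCOC(C)=O)[nH]c2C)cc1OC | target

**Count**

Total steps: 4. Longest linear sequence: 4 steps (1 → 2 → 5 → 6 → 8).

**Steps most likely to fail**

1. Step 4. Chain-walking isomerisation of the terminal alkene to the internal (allylic acetate) isomer may outpace C–H addition, or the N–H imidazole may bind rhodium too strongly for turnover. The fallback sets out from 6 and comes back at 8, using C2-lithiation chemistry. Treatment of 6 with NaH and SEM-Cl in THF–DMF should give 4-[2-(3,4-dimethoxyphenyl)ethyl]-5-methyl-1-{[2-(trimethylsilyl)ethoxy]methyl}-1H-imidazole F1, formed together with its N-regioisomer, which behaves the same way and converges on deprotection. Deprotonation with n-BuLi in THF at −78 °C should give the 2-lithio derivative, 2-lithio-4-[2-(3,4-dimethoxyphenyl)ethyl]-5-methyl-1-{[2-(trimethylsilyl)ethoxy]methyl}imidazole F2, which is not isolated. Alkylation with tert-butyl(4-iodobutoxy)dimethylsilane should give 2-[4-(tert-butyldimethylsilyloxy)butyl]-4-[2-(3,4-dimethoxyphenyl)ethyl]-5-methyl-1-{[2-(trimethylsilyl)ethoxy]methyl}-1H-imidazole F3. Aqueous HCl in EtOH at reflux should remove both the SEM and the TBS group to give cypholophine, 4-{4-[2-(3,4-dimethoxyphenyl)ethyl]-5-methyl-1H-imidazol-2-yl}butan-1-ol F4. Acetylation with Ac2O and pyridine in CH2Cl2, followed by a methanol work-up that cleaves any N-acetylimidazole, should give 8.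

2. Step 2. Deprotonation of the imidazole N–H may leave a poorly soluble, weakly electrophilic imidazolide aldehyde, so that olefination stalls. The fallback sets out from 3 and comes back at 5. Tritylation of 3 with TrCl and Et3N in DMF should give 5-methyl-1-trityl-1H-imidazole-4-carbaldehyde F5; the N-regiochemistry is immaterial because the group is removed. Wittig reaction with ylide 4, made from 2 and KOtBu in THF, should give 4-[(E)-2-(3,4-dimethoxyphenyl)ethenyl]-5-methyl-1-trityl-1H-imidazole F6, again as an E/Z mixture. Detritylation in AcOH–H2O at 60 °C should return 5.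

3. Step 3. Coordination of the basic imidazole nitrogen to palladium may poison the catalyst and leave the alkene incompletely reduced. The fallback sets out from 5 and comes back at 6 by metal-free diimide reduction: p-toluenesulfonyl hydrazide and NaOAc in refluxing THF–H2O generate diimide in the flask, which should transfer H2 to the styryl double bond in a concerted way. This fallback makes no new compound (F0).

**Further compounds**

F1 | step 4 | 4-[2-(3,4-dimethoxyphenyl)ethyl]-5-methyl-1-{[2-(trimethylsilyl)ethoxy]methyl}-1H-imidazole | COc1ccc(CCc2ncn(COCC[Si](C)(C)C)c2C)cc1OC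
F2 | step 4 | 2-lithio-4-[2-(3,4-dimethoxyphenyl)ethyl]-5-methyl-1-{[2-(trimethylsilyl)ethoxy]methyl}imidazole (not isolated) | COc1ccc(CCc2nc([Li])n(COCC[Si](C)(C)C)c2C)cc1OC
F3 | step 4 | 2-[4-(tert-butyldimethylsilyloxy)butyl]-4-[2-(3,4-dimethoxyphenyl)ethyl]-5-methyl-1-{[2-(trimethylsilyl)ethoxy]methyl}-1H-imidazole | COc1ccc(CCc2nc(CCCCO[Si](C)(C)C(C)(C)C)n(COCC[Si](C)(C)C)c2C)cc1OC
F4 | step 4 | cypholophine, 4-{4-[2-(3,4-dimethoxyphenyl)ethyl]-5-methyl-1H-imidazol-2-yl}butan-1-ol | COc1ccc(CCc2nc(CCCCO)[nH]c2C)cc1OC
F5 | step 2 | 5-methyl-1-trityl-1H-imidazole-4-carbaldehyde | Cc1c(C=O)ncn1C(c1ccccc1)(c1ccccc1)c1ccccc1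
F6 | step 2 | 4-[(E)-2-(3,4-dimethoxyphenyl)ethenyl]-5-methyl-1-trityl-1H-imidazole | COc1ccc(/C=C/c2ncn(C(c3ccccc3)(c3ccccc3)c3ccccc3)c2C)cc1OC
F0 | step 3 | none | none
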